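The target is the C2-symmetric head-to-head dimer of the lindenane dienolide chloranthalactone A: its cyclobutane C8–C9–C9′–C8′ (C8/C8′ the adjacent oxygen-bearing spiro carbons shared with the butenolides, C9/C9′ the CH carbons next to the methyl-bearing C10/C10′) is the union of two enol-lactone C8=C9 bonds. Cutting C8–C8′ and C9–C9′ leaves two identical monomers. The key step, a biomimetic [2+2] photodimerisation of the γ-alkylidenebutenolide, forms both bonds, the four-membered ring and four stereocentres at once. Its precursor, chloranthalactone A, is built from (+)-verbenone by vinyl conjugate addition, cyclobutane fragmentation, intramolecular carbene cyclopropanation and pyruvate butenolide annulation.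

Key step: step 12

Remark: carbons are numbered as in lindenane (cyclopropane C1–C2–C3, C4=C15H2, C5, C6, C7, C8, C9, C10 bearing methyl C14, C11–C13 the propanoate carbons, primes for the second half), and (1R,5R)-(+)-verbenone is taken to be commercially available in high enantiomeric purity.

Step 1
Reactants: 1 (1R,5R)-(+)-verbenone; 2 vinylmagnesium bromide
Product: 3 (1R,4S,5S)-4-ethenyl-4,6,6-trimethylbicyclo[3.1.1]heptan-2-one
Conditions: CuBr·SMe2 (cat.), THF, −40 °C to 0 °C; then H2O
Reagents that add atoms: none
Why: Copper-catalysed conjugate addition of the Grignard reagent to the β,β-disubstituted enone delivers the vinyl group from the face of the CH2 bridge, anti to the gem-dimethyl bridge, which sets the quaternary centre (future C10) with its methyl syn to the CMe2 bridge.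

Step 2
Reactants: 3 (1R,4S,5S)-4-ethenyl-4,6,6-trimethylbicyclo[3.1.1]heptan-2-one
Product: 4 (4S,5S)-5-ethenyl-5-methyl-4-(prop-1-en-2-yl)cyclohex-1-en-1-yl acetate
Conditions: Zn(OAc)2, BF3·OEt2, Ac2O, 0 °C to rt
Reagents that add atoms: acetic anhydride, CC(=O)OC(C)=O
Why: Lewis-acid-promoted, carbonyl-assisted fragmentation of the strained cyclobutane (cleavage between the α-carbon and the CMe2 carbon) gives a tertiary cation that loses a methyl proton to the isopropenyl group while the enolate is captured as its acetate; no stereocentre is touched, so vinyl and isopropenyl are trans as dictated by step 1.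

Step 3
Reactants: 4 (4S,5S)-5-ethenyl-5-methyl-4-(prop-1-en-2-yl)cyclohex-1-en-1-yl acetate
Product: 5 (3S,4S)-3-ethenyl-3-methyl-4-(prop-1-en-2-yl)cyclohexan-1-one
Conditions: K2CO3 (cat.), MeOH, rt
Reagents that add atoms: none
Why: Base-catalysed transesterification of the enol acetate with methanol releases the ketone, which has no stereocentre α to the carbonyl and so cannot epimerise.

Step 4
Reactants: 5 (3S,4S)-3-ethenyl-3-methyl-4-(prop-1-en-2-yl)cyclohexan-1-one
Product: 6 (7S,8S)-7-ethenyl-7-methyl-8-(prop-1-en-2-yl)-1,4-dioxaspiro[4.5]decane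
Conditions: HOCH2CH2OH, PPTS (cat.), benzene, reflux (Dean–Stark)
Reagents that add atoms: ethylene glycol, OCCO
Why: Acid-catalysed ketalisation with azeotropic removal of water masks the C8 ketone against the allylic oxidation and keeps the later hydrazone formation confined to the aldehyde.

Step 5
Reactants: 6 (7S,8S)-7-ethenyl-7-methyl-8-(prop-1-en-2-yl)-1,4-dioxaspiro[4.5]decane
Product: 7 2-[(7S,8R)-7-ethenyl-7-methyl-1,4-dioxaspiro[4.5]decan-8-yl]prop-2-en-1-ol
Conditions: SeO2 (cat.), t-BuOOH, CH2Cl2, rt
Reagents that add atoms: tert-butyl hydroperoxide, CC(C)(C)OO (its oxygen is relayed through catalytic SeO2, O=[Se]=O)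
Why: Riley allylic oxidation (ene reaction, then [2,3]-sigmatropic shift) takes place on the more electron-rich 1,1-disubstituted alkene at its methyl group, while the vinyl group on quaternary C10 has no allylic hydrogen and stays inert.

Step 6
Reactants: 7 2-[(7S,8R)-7-ethenyl-7-methyl-1,4-dioxaspiro[4.5]decan-8-yl]prop-2-en-1-ol
Product: 8 2-[(7S,8R)-7-ethenyl-7-methyl-1,4-dioxaspiro[4.5]decan-8-yl]prop-2-enal
Conditions: Dess–Martin periodinane, pyridine, CH2Cl2, 0 °C to rt
Reagents that add atoms: none
Why: Dess–Martin oxidation converts the primary allylic alcohol into the 2-substituted acrolein under buffered conditions that spare the dioxolane, both alkenes and the C5 centre next to the new enal.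

Step 7
Reactants: 8 2-[(7S,8R)-7-ethenyl-7-methyl-1,4-dioxaspiro[4.5]decan-8-yl]prop-2-enal
Product: 9 N′-{(E)-2-[(7S,8R)-7-ethenyl-7-methyl-1,4-dioxaspiro[4.5]decan-8-yl]prop-2-en-1-ylidene}-4-methylbenzenesulfonohydrazide
Conditions: TsNHNH2, MeOH, rt
Reagents that add atoms: p-toluenesulfonyl hydrazide, Cc1ccc(cc1)S(=O)(=O)NN
Why: Condensation of the only free carbonyl group, the aldehyde, with the sulfonyl hydrazide should give the E-configured α,β-unsaturated tosylhydrazone.

Step 8
Reactants: 9 N′-{(E)-2-[(7S,8R)-7-ethenyl-7-methyl-1,4-dioxaspiro[4.5]decan-8-yl]prop-2-en-1-ylidene}-4-methylbenzenesulfonohydrazide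
Product: 12 8,8-ethylenedioxy-(1R,3S,5S,10S)-11,12,13-trinorlinden-4(15)-ene, via hydrazone sodium salt 10 (not isolated), via vinyl diazoalkane 11 (not isolated)
Conditions: NaH, 1,4-dioxane, rt; then Pd2(dba)3 (cat.), 60 °C
Reagents that add atoms: none
Why: Bamford–Stevens loss of sulfinate from the hydrazone salt gives the vinyl diazoalkane, whose palladium carbene cyclopropanates the tethered vinyl group (intramolecular carbene cyclopropanation); the tether enforces the cis 3/5 fusion, the trans-diequatorial arms on C5 and C10 give the trans 5/6 fusion, and the alkene reacts through its ground-state rotamer with C=C eclipsing the C10–CH3 bond, so that C2 ends on the methyl face and C1 and C3 are set as in the target.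

Step 9
Reactants: 12 8,8-ethylenedioxy-(1R,3S,5S,10S)-11,12,13-trinorlinden-4(15)-ene
Product: 13 (1R,3S,5S,10S)-11,12,13-trinorlinden-4(15)-en-8-one
Conditions: AcOH/THF/H2O, 40 °C
Reagents that add atoms: water, O
Why: Mild aqueous-acid hydrolysis of the dioxolane should free the C8 ketone without protonating the methylenecyclopropane unit.

Step 10
Reactants: 13 (1R,3S,5S,10S)-11,12,13-trinorlinden-4(15)-en-8-one; 14 ethyl pyruvate
Product: 16 ethyl 2-hydroxy-2-[(1R,3S,5S,10S)-8-oxo-11,12,13-trinorlinden-4(15)-en-7-yl]propanoate (C7/C11 epimer mixture), via lithium enolate 15 (not isolated)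
Conditions: LiN(i-Pr)2, THF, −78 °C; then ethyl pyruvate, −78 °C; AcOH quench
Reagents that add atoms: none
Why: Kinetic deprotonation by the hindered amide base should occur at C7, away from the neopentyl C9 next to quaternary C10, and the lithium enolate undergoes a crossed aldol addition to the highly electrophilic keto group of the pyruvate; the new centres at C7 and C11 are left uncontrolled because both become sp2 in step 11.

Step 11
Reactants: 16 ethyl 2-hydroxy-2-[(1R,3S,5S,10S)-8-oxo-11,12,13-trinorlinden-4(15)-en-7-yl]propanoate
Product: 18 chloranthalactone A, via alkylidene keto ester 17 (not isolated)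
Conditions: p-TsOH·H2O (cat.), benzene, reflux (Dean–Stark)
Reagents that add atoms: none
Why: Acid-catalysed dehydration of the β-hydroxy ketone gives the alkylidene keto ester, whose C8 enol (possible only toward C9) lactonises onto the cis-disposed ester with loss of ethanol, a butenolide annulation that ends in the fully conjugated γ-alkylidenebutenolide.

Step 12
Reactants: 18 chloranthalactone A (two molecules)
Product: 19 chloranthalactone F, the anti head-to-head C8–C8′/C9–C9′ cyclobutane dimer (target)
Conditions: hν (medium-pressure Hg lamp, Pyrex filter), degassed hexane, rt, high concentration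
Reagents that add atoms: none
Why: Excitation of the cross-conjugated γ-alkylidenebutenolide chromophore, followed by intersystem crossing, lets the terminal carbon C9 of one molecule bond to C9′ of a ground-state molecule, giving a 1,4-diradical whose centres C8 and C8′ are each allylic, α-oxygenated and conjugated to a lactone carbonyl; spin inversion and radical recombination then form the C8–C8′ bond. This is an enone-type head-to-head [2+2] photodimerisation, the reaction type by which simple 5-alkylidenefuran-2-ones and cyclic enones dimerise. The only ring closed is the cyclobutane C8–C9–C9′–C8′, by intermolecular bond formation followed by 1,4-diradical collapse, and each cyclohexane must be cis-fused to it. All four new stereocentres (C8, C9, C8′, C9′) are set by approach to the α face of each dienolide, anti to the axial C14 methyl on C10 that flanks C9, and by the anti arrangement of the two halves in the diradical (O8/O8′ and H9/H9′ trans), which keeps the lactone dipoles and ring systems apart. The step needs chemoselectivity for C8=C9, head-to-head regioselectivity and α/α facial selectivity: C8=C9 is the unhindered terminus of the only chromophore excited above 300 nm and gives the best stabilised diradical, C7=C11 is tetrasubstituted, and C4=C15 is an isolated alkene that is not excited.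

Compound list
1 | (1R,5R)-(+)-verbenone, (1R,5R)-4,6,6-trimethylbicyclo[3.1.1]hept-3-en-2-one | CC1=CC(=O)[C@@H]2C[C@H]1C2(C)C | starting material
2 | vinylmagnesium bromide | C=C[Mg]Br | starting material
3 | (1R,4S,5S)-4-ethenyl-4,6,6-trimethylbicyclo[3.1.1]heptan-2-one (vinyl anti to the CMe2 bridge) | O=C1C[C@@](C)(C=C)[C@H]2C[C@@H]1C2(C)C | intermediate
4 | (4S,5S)-5-ethenyl-5-methyl-4-(prop-1-en-2-yl)cyclohex-1-en-1-yl acetate (vinyl and isopropenyl trans) | CC(=O)OC1=CC[C@@H](C(C)=C)[C@](C)(C=C)C1 | intermediate
5 | (3S,4S)-3-ethenyl-3-methyl-4-(prop-1-en-2-yl)cyclohexan-1-one | O=C1C[C@@](C)(C=C)[C@H](C(C)=C)CC1 | intermediate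
6 | (7S,8S)-7-ethenyl-7-methyl-8-(prop-1-en-2-yl)-1,4-dioxaspiro[4.5]decane | C1COC2(O1)C[C@@](C)(C=C)[C@H](C(C)=C)CC2 | intermediate
7 | 2-[(7S,8R)-7-ethenyl-7-methyl-1,4-dioxaspiro[4.5]decan-8-yl]prop-2-en-1-ol | C1COC2(O1)C[C@@](C)(C=C)[C@H](C(CO)=C)CC2 | intermediate
8 | 2-[(7S,8R)-7-ethenyl-7-methyl-1,4-dioxaspiro[4.5]decan-8-yl]prop-2-enal | C1COC2(O1)C[C@@](C)(C=C)[C@H](C(C=O)=C)CC2 | intermediate
9 | N′-{(E)-2-[(7S,8R)-7-ethenyl-7-methyl-1,4-dioxaspiro[4.5]decan-8-yl]prop-2-en-1-ylidene}-4-methylbenzenesulfonohydrazide | C1COC2(O1)C[C@@](C)(C=C)[C@H](C(=C)/C=N/NS(=O)(=O)c3ccc(C)cc3)CC2 | intermediate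
10 | sodium salt of tosylhydrazone 9 | C1COC2(O1)C[C@@](C)(C=C)[C@H](C(=C)/C=N/[N-]S(=O)(=O)c3ccc(C)cc3)CC2.[Na+] | intermediate
11 | (7S,8R)-8-(3-diazoprop-1-en-2-yl)-7-ethenyl-7-methyl-1,4-dioxaspiro[4.5]decane | C1COC2(O1)C[C@@](C)(C=C)[C@H](C(=C)C=[N+]=[N-])CC2 | intermediate
12 | 8,8-ethylenedioxy-(1R,3S,5S,10S)-11,12,13-trinorlinden-4(15)-ene (cyclopropane cis-fused, C2 syn to the C14 methyl; 5/6 fusion trans) | C=C1[C@H]2C[C@H]2[C@@]2(C)[C@H]1CCC1(OCCO1)C2 | intermediate
13 | (1R,3S,5S,10S)-11,12,13-trinorlinden-4(15)-en-8-one | C=C1[C@H]2C[C@H]2[C@@]2(C)[C@H]1CCC(=O)C2 | intermediate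
14 | ethyl pyruvate | CCOC(=O)C(C)=O | starting material
15 | lithium 7-en-8-olate of ketone 13 | C=C1[C@H]2C[C@H]2[C@@]2(C)[C@H]1CC=C([O-])C2.[Li+] | intermediate
16 | ethyl 2-hydroxy-2-[(1R,3S,5S,10S)-8-oxo-11,12,13-trinorlinden-4(15)-en-7-yl]propanoate (epimers at C7 and C11) | C=C1[C@H]2C[C@H]2[C@@]2(C)[C@H]1CC(C(C)(O)C(=O)OCC)C(=O)C2 | intermediate
17 | ethyl 2-[(1R,3S,5S,10S)-8-oxo-11,12,13-trinorlinden-4(15)-en-7-ylidene]propanoate (E/Z mixture) | C=C1[C@H]2C[C@H]2[C@@]2(C)[C@H]1CC(=C(C)C(=O)OCC)C(=O)C2 | intermediate
18 | chloranthalactone A, (1R,3S,5S,10S)-linda-4(15),7(11),8-trien-12,8-olide | C=C1[C@H]2C[C@H]2[C@@]2(C)[C@H]1CC1=C(C)C(=O)OC1=C2 | intermediate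
19 | chloranthalactone F: cyclobutane C8–C9–C9′–C8′ on the α face of both halves, O8/O8′ trans, H9/H9′ trans | C=C1[C@H]2C[C@H]2[C@@]2(C)[C@H]1CC1=C(C)C(=O)O[C@]13[C@H]2[C@H]1[C@@]2(C)[C@@H]4C[C@@H]4C(=C)[C@@H]2CC2=C(C)C(=O)O[C@@]213 | target

Total step count: 12
Longest linear sequence: 12 steps (fully linear from compound 1)

Steps most likely to fail

Step 8. The vinyl diazoalkane may close to a pyrazole by 1,5-electrocyclisation before the metal captures it, and carbene transfer through the minor vinyl rotamer would erode the facial selectivity at C1 and C3.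

Step 12. Head-to-tail or syn coupling, oligomerisation through the diradical, and unimolecular photoisomerisation of the dienolide may compete. The fallback is a ground-state radical-cation cycloaddition that sets out from 18 and comes back at 19. Single-electron oxidation of the electron-rich 1-acyloxydiene unit with a catalytic aminium salt, (4-BrC6H4)3N+ SbCl6−, in CH2Cl2 at 0 °C should start a hole-catalysed [2+2] cyclodimerisation. The radical cation should bond through C9 to C9′ of a neutral molecule, and the distonic intermediate should close at C8–C8′ before back electron transfer. This way makes no compound outside the list (F0).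

Step 10. Partial enolisation toward C9, proton transfer from the enolisable pyruvate to the enolate, and retro-aldol cleavage during work-up may all lower the outcome. The fallback uses an enamine in place of the metal enolate and sets out from ketone 13. Condensation with pyrrolidine (benzene, Dean–Stark) should give, under thermodynamic control, the less hindered pyrrolidine enamine F1 with its double bond toward C7. This should add to ethyl pyruvate 14 under neutral conditions (Stork enamine aldol-type addition). Buffered hydrolysis (aq. AcOH/NaOAc) comes back to the route at aldol adduct 16.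

Further compounds
F0 | step 12 | none | none
F1 | step 10 | 1-[(1R,3S,5S,10S)-11,12,13-trinorlinda-4(15),7-dien-8-yl]pyrrolidine | C=C1[C@H]2C[C@H]2[C@@]2(C)[C@H]1CC=C(N3CCCC3)C2
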